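**Retrosynthetic overview**

1. The target is reached by acylating the two primary hydroxyls of a triol. The triol comes, by fluoride and then mild acid, from a 3-silyl-2-(silyloxymethyl)cyclohexenone whose side-chain diol is held as a dioxolane.
2. The six-membered enone ring (C1 = C=O, C2 = C–CH2O, C3 = CH=, C4 = CH2, C5 = stereocentre, C6 = CH2) is opened to a 3-substituted cyclobutanone plus BnMe2Si–C≡C–CH2OTBS. A nickel-catalysed, diastereoselective two-carbon ring expansion forms C1–C2 and C3–C4 in one operation.
3. Enabling feature: C5 carries two CH2 arms (C4 and C6) besides the side chain. Tying both arms to the carbonyl carbon C1 gives a four-membered ketone with a local mirror plane through C1 and C5. C2=C3 then enters as an alkyne between C1 and one of two diastereotopic CH2 groups, and that single choice creates the C5 stereocentre, the enone and the C2 branch.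
4. The skipped diene comes from a ruthenium Alder-ene coupling of 3-ethynylcyclobutanone dimethyl ketal with (R)-4-allyl-2,2,4-trimethyl-1,3-dioxolane, itself made from (S)-2-methylglycidol and a vinyl Grignard reagent.
5. Ring order: the cyclobutane is purchased (temporary) and the dioxolane (temporary) is formed in step 4. The cyclohexenone, the only ring of the target, is formed in step 8, and the dioxolane is opened in step 10.

Key step: step 8

Remark: the sense of induction of the phosphoramidite in step 8 cannot be derived with certainty from a model; both antipodes of the ligand are equally available, and the one that favours 14 over its C5 epimer, as judged from the first run, is the one used.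

**Route**

Step 1
Reactants: 1 methyl 3,3-dimethoxycyclobutane-1-carboxylate
Product: 2 3,3-dimethoxycyclobutane-1-carbaldehyde
Conditions: i-Bu2AlH (1.05 equiv), CH2Cl2, −78 °C; then aq. potassium sodium tartrate
Reagents that add atoms: none
Why: Partial reduction of an ester to the aldehyde with i-Bu2AlH, which at −78 °C delivers one hydride and releases the aldehyde only on aqueous work-up, while the dimethyl ketal is inert and no stereocentre is present.

Step 2
Reactants: 2 3,3-dimethoxycyclobutane-1-carbaldehyde
Product: 3 3-ethynyl-1,1-dimethoxycyclobutane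
Conditions: dimethyl (1-diazo-2-oxopropyl)phosphonate (1.2 equiv), K2CO3 (2 equiv), MeOH, 0 °C to rt
Reagents that add atoms: dimethyl (1-diazo-2-oxopropyl)phosphonate, CC(=O)C(=[N+]=[N-])P(=O)(OC)OC
Why: Seyferth–Gilbert homologation in its Ohira–Bestmann form: methanolysis of the reagent liberates dimethyl (diazomethyl)phosphonate, whose anion turns the aldehyde into the terminal alkyne under conditions (K2CO3, MeOH) that leave the ketal untouched.

Step 3
Reactants: 4 (S)-2-methylglycidol [(S)-(2-methyloxiran-2-yl)methanol]
Product: 5 (R)-2-methylpent-4-ene-1,2-diol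
Conditions: CH2=CHMgBr (3 equiv), CuI (10 mol %), THF, −30 to 0 °C; then H2O
Reagents that add atoms: vinylmagnesium bromide, C=C[Mg]Br
Why: Copper-catalysed Grignard opening of a 2,2-disubstituted epoxide at its unsubstituted CH2 (SN2), in which no bond to the quaternary stereocentre is broken, so that (S)-4 gives (R)-5 with unchanged spatial arrangement (the descriptor changes only through the CIP ranking, and the degenerate Payne isomer of the alkoxide leads to the same enantiomer).

Step 4
Reactants: 5 (R)-2-methylpent-4-ene-1,2-diol
Product: 6 (R)-4-allyl-2,2,4-trimethyl-1,3-dioxolane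
Conditions: Me2C(OMe)2, PPTS (cat.), CH2Cl2, rt
Reagents that add atoms: 2,2-dimethoxypropane, COC(C)(C)OC
Why: Acid-catalysed transacetalisation (isopropylidene acetal formation) masks the primary and the tertiary hydroxyl in one temporary dioxolane ring that is inert to the ruthenium, nickel and fluoride steps, without touching the stereocentre.

Step 5
Reactants: 3 3-ethynyl-1,1-dimethoxycyclobutane; 6 (R)-4-allyl-2,2,4-trimethyl-1,3-dioxolane (1.2 equiv)
Product: 7 (4R)-4-[(1E)-4-(3,3-dimethoxycyclobutyl)penta-1,4-dien-1-yl]-2,2,4-trimethyl-1,3-dioxolane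
Conditions: [CpRu(MeCN)3]PF6 (5 mol %), acetone, rt
Reagents that add atoms: none
Why: Ruthenium-catalysed alkene–alkyne coupling (intermolecular Alder-ene-type reaction with a cationic cyclopentadienyl complex of divalent ruthenium), which joins the internal alkyne carbon of 3 to the terminal alkene carbon of 6 and shifts the only allylic hydrogens of 6, those next to the quaternary centre, so that the branched 1,1-disubstituted alkene and the E-configured disubstituted alkene of the skipped diene arise together with the stereocentre untouched.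

Step 6
Reactants: 7 (4R)-4-[(1E)-4-(3,3-dimethoxycyclobutyl)penta-1,4-dien-1-yl]-2,2,4-trimethyl-1,3-dioxolane
Product: 8 3-{(4E)-5-[(4R)-2,2,4-trimethyl-1,3-dioxolan-4-yl]penta-1,4-dien-2-yl}cyclobutan-1-one
Conditions: TsOH·H2O (5 mol %), acetone/H2O (20:1), rt
Reagents that add atoms: water, O
Why: Acid-catalysed ketal cleavage by exchange with wet acetone (transketalisation/hydrolysis) frees the cyclobutanone, while the dioxolane, itself an acetone ketal, is held in place by the solvent.

Step 7
Reactants: 9 tert-butyldimethyl(prop-2-yn-1-yloxy)silane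
Product: 11 benzyl{3-[(tert-butyldimethylsilyl)oxy]prop-1-yn-1-yl}dimethylsilane, via lithium acetylide 10 (not isolated)
Conditions: n-BuLi (1.05 equiv), THF, −78 °C; then BnMe2SiCl, −78 °C to rt
Reagents that add atoms: benzylchlorodimethylsilane, C[Si](C)(Cl)Cc1ccccc1
Why: Deprotonation of the terminal alkyne and C-silylation of the lithium acetylide with a chlorosilane (standard alkynylsilane synthesis), the benzyldimethylsilyl group being chosen because it steers the regiochemistry of step 8 and is lost to fluoride in step 9.

Step 8
Reactants: 8 3-{(4E)-5-[(4R)-2,2,4-trimethyl-1,3-dioxolan-4-yl]penta-1,4-dien-2-yl}cyclobutan-1-one; 11 benzyl{3-[(tert-butyldimethylsilyl)oxy]prop-1-yn-1-yl}dimethylsilane (2 equiv)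
Product: 14 (5S)-3-[benzyl(dimethyl)silyl]-2-{[(tert-butyldimethylsilyl)oxy]methyl}-5-{(4E)-5-[(4R)-2,2,4-trimethyl-1,3-dioxolan-4-yl]penta-1,4-dien-2-yl}cyclohex-2-en-1-one, via spiro oxanickelacyclopentene 12 (not isolated), via seven-membered nickelacycle 13 (not isolated)
Conditions: Ni(cod)2 (10 mol %), BINOL-derived N,N-bis(1-phenylethyl)phosphoramidite (20 mol %; all-like diastereomer, the enantiomer that delivers (5S)-14), toluene, 80 °C
Reagents that add atoms: none
Why: Proposed new method: zerovalent nickel couples the ketone carbonyl of 8 and the alkyne of 11 by oxidative cyclisation (silicon-bearing carbon on nickel, oxymethyl-bearing carbon bonded to C1) to the spiro oxanickelacyclopentene 12, β-carbon elimination then cleaves one of the two diastereotopic C1–CH2 bonds of the four-membered ring to give the seven-membered alkyl(alkenyl) nickelacycle 13 of divalent nickel, and C(sp3)–C(sp2) reductive elimination releases the cyclohexenone and the catalyst. The closest known reaction types are the ligand-achiral nickel-catalysed intermolecular insertion of internal alkynes into 3-substituted cyclobutanones (formal [4+2]) and the enantioselective intramolecular alkene insertions of 3-substituted cyclobutanones under Ni(cod)2 with a chiral phosphoramidite; new is the diastereotopic-bond-selective intermolecular case with a silylalkyne. The six-membered ring is closed not by cyclisation of an open chain but by two-carbon ring expansion: C1–C2 is made in the oxidative cyclisation and C3–C4 by reductive elimination that contracts the seven-membered nickelacycle to the carbocycle. The C5 stereocentre is created in the β-carbon elimination, where the chiral phosphoramidite on nickel decides which diastereotopic acyl–CH2 bond migrates to the metal (catalyst control, the remote dioxolane centre being a spectator), and the local mirror symmetry of the cyclobutanone ring of 8 means that this is the only stereochemical choice to be made (5S in 14 is the spatial arrangement of 5R in the target). The step needs regioselectivity (silyl at C3, CH2OTBS at C2), secured by the α-silyl effect and the bulk of the BnMe2Si group that place silicon next to nickel, and chemoselectivity, secured by the much higher affinity of zerovalent nickel for the alkyne and the strained ketone than for the unactivated alkenes of the side chain and by reductive elimination from the seven-membered nickelacycle outrunning β-hydride elimination.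

Step 9
Reactants: 14 (5S)-3-[benzyl(dimethyl)silyl]-2-{[(tert-butyldimethylsilyl)oxy]methyl}-5-{(4E)-5-[(4R)-2,2,4-trimethyl-1,3-dioxolan-4-yl]penta-1,4-dien-2-yl}cyclohex-2-en-1-one
Product: 15 (5R)-2-(hydroxymethyl)-5-{(4E)-5-[(4R)-2,2,4-trimethyl-1,3-dioxolan-4-yl]penta-1,4-dien-2-yl}cyclohex-2-en-1-one
Conditions: Bu4NF·3H2O (3 equiv), THF, 0 °C to rt
Reagents that add atoms: none
Why: Fluoride desilylation of two known types in one flask: cleavage of the O–TBS ether frees the C2 hydroxymethyl group, and the fluoride-labile alkenyl(benzyl)dimethylsilane undergoes fluoride-promoted protodesilylation at C3, assisted by the alkoxide that lies cis to silicon across the ring alkene (pentacoordinate siliconate, carbon-to-oxygen silyl shift, protonation at C3, cleavage of the new O–Si bond), no stereocentre being touched (C5 becomes R only because silicon no longer ranks the C4 branch first).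

Step 10
Reactants: 15 (5R)-2-(hydroxymethyl)-5-{(4E)-5-[(4R)-2,2,4-trimethyl-1,3-dioxolan-4-yl]penta-1,4-dien-2-yl}cyclohex-2-en-1-one
Product: 16 (5R)-5-[(4E,6R)-6,7-dihydroxy-6-methylhepta-1,4-dien-2-yl]-2-(hydroxymethyl)cyclohex-2-en-1-one
Conditions: AcOH/H2O (4:1), rt to 40 °C
Reagents that add atoms: none
Why: Mild aqueous-acid hydrolysis of the isopropylidene acetal opens the temporary dioxolane ring to the primary/tertiary diol, the tertiary allylic alcohol being protected against ionisation by the electron-withdrawing neighbouring CH2OH and the stereocentres not being involved.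

Step 11
Reactants: 16 (5R)-5-[(4E,6R)-6,7-dihydroxy-6-methylhepta-1,4-dien-2-yl]-2-(hydroxymethyl)cyclohex-2-en-1-one
Product: 17 [(2R,3E)-2-hydroxy-2-methyl-6-{(1R)-4-[(isobutyryloxy)methyl]-5-oxocyclohex-3-en-1-yl}hepta-3,6-dien-1-yl] 2-methylpropanoate (CNP0536801.1)
Conditions: i-PrCOCl (2.3 equiv), pyridine, CH2Cl2, −20 to 0 °C
Reagents that add atoms: isobutyryl chloride, CC(C)C(Cl)=O
Why: Chemoselective O-acylation with an acid chloride and pyridine: the two primary hydroxyls react far faster than the hindered tertiary allylic one, and the absence of DMAP avoids SN2′ attack of a nucleophilic catalyst on the newly formed Morita–Baylis–Hillman-type allylic ester.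

**Compound list**

1 | methyl 3,3-dimethoxycyclobutane-1-carboxylate | COC(=O)C1CC(OC)(OC)C1 | starting material
2 | 3,3-dimethoxycyclobutane-1-carbaldehyde | O=CC1CC(OC)(OC)C1 | intermediate
3 | 3-ethynyl-1,1-dimethoxycyclobutane | C#CC1CC(OC)(OC)C1 | intermediate
4 | (S)-2-methylglycidol, (S)-(2-methyloxiran-2-yl)methanol | C[C@]1(CO)CO1 | starting material
5 | (R)-2-methylpent-4-ene-1,2-diol | C=CC[C@@](C)(O)CO | intermediate
6 | (R)-4-allyl-2,2,4-trimethyl-1,3-dioxolane | C=CC[C@@]1(C)OC(C)(C)OC1 | intermediate
7 | (4R)-4-[(1E)-4-(3,3-dimethoxycyclobutyl)penta-1,4-dien-1-yl]-2,2,4-trimethyl-1,3-dioxolane | C=C(C/C=C/[C@@]1(C)OC(C)(C)OC1)C1CC(OC)(OC)C1 | intermediate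
8 | 3-{(4E)-5-[(4R)-2,2,4-trimethyl-1,3-dioxolan-4-yl]penta-1,4-dien-2-yl}cyclobutan-1-one | C=C(C/C=C/[C@@]1(C)OC(C)(C)OC1)C1CC(=O)C1 | intermediate
9 | tert-butyldimethyl(prop-2-yn-1-yloxy)silane | C#CCO[Si](C)(C)C(C)(C)C | starting material
10 | lithium acetylide of 9, lithium 3-[(tert-butyldimethylsilyl)oxy]prop-1-yn-1-ide (not isolated) | [Li]C#CCO[Si](C)(C)C(C)(C)C | intermediate
11 | benzyl{3-[(tert-butyldimethylsilyl)oxy]prop-1-yn-1-yl}dimethylsilane | C[Si](C)(Cc1ccccc1)C#CCO[Si](C)(C)C(C)(C)C | intermediate
12 | spiro oxanickelacyclopentene from 8, 11 and nickel: 1-oxa-2-nickelacyclopent-3-ene spiro-fused to the cyclobutane, silyl on the carbon bound to nickel (phosphoramidite on nickel not drawn; configuration at the spiro carbon left open; not isolated) | C=C(C/C=C/[C@@]1(C)OC(C)(C)OC1)C1CC2(C1)O[Ni]C([Si](C)(C)Cc1ccccc1)=C2CO[Si](C)(C)C(C)(C)C | intermediate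
13 | seven-membered nickelacycle, 1-nickelacyclohept-2-en-4-one with 2-silyl, 3-(silyloxymethyl) and 6-alkenyl groups, ring CH configured as in 14 (phosphoramidite on nickel not drawn; not isolated) | C=C(C/C=C/[C@@]1(C)OC(C)(C)OC1)[C@H]1CC(=O)C(CO[Si](C)(C)C(C)(C)C)=C([Si](C)(C)Cc2ccccc2)[Ni]C1 | intermediate
14 | (5S)-3-[benzyl(dimethyl)silyl]-2-{[(tert-butyldimethylsilyl)oxy]methyl}-5-{(4E)-5-[(4R)-2,2,4-trimethyl-1,3-dioxolan-4-yl]penta-1,4-dien-2-yl}cyclohex-2-en-1-one | C=C(C/C=C/[C@@]1(C)OC(C)(C)OC1)[C@@H]1CC([Si](C)(C)Cc2ccccc2)=C(CO[Si](C)(C)C(C)(C)C)C(=O)C1 | intermediate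
15 | (5R)-2-(hydroxymethyl)-5-{(4E)-5-[(4R)-2,2,4-trimethyl-1,3-dioxolan-4-yl]penta-1,4-dien-2-yl}cyclohex-2-en-1-one | C=C(C/C=C/[C@@]1(C)OC(C)(C)OC1)[C@@H]1CC=C(CO)C(=O)C1 | intermediate
16 | (5R)-5-[(4E,6R)-6,7-dihydroxy-6-methylhepta-1,4-dien-2-yl]-2-(hydroxymethyl)cyclohex-2-en-1-one | C=C(C/C=C/[C@@](C)(O)CO)[C@@H]1CC=C(CO)C(=O)C1 | intermediate
17 | [(2R,3E)-2-hydroxy-2-methyl-6-{(1R)-4-[(isobutyryloxy)methyl]-5-oxocyclohex-3-en-1-yl}hepta-3,6-dien-1-yl] 2-methylpropanoate, CNP0536801.1 | C=C(C/C=C/[C@@](C)(O)COC(=O)C(C)C)[C@@H]1CC=C(COC(=O)C(C)C)C(=O)C1 | target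

**Step count and risks**

Total step count: 11. Longest linear sequence: 8 steps (1, 2, 5, 6, 8, 9, 10, 11 from 1; equally 3, 4, 5, 6, 8, 9, 10, 11 from 4).

Steps most likely to fail:

1. Step 8 (Proposed new method). Three processes are at risk: insufficient discrimination of the two diastereotopic acyl–CH2 bonds in the β-carbon elimination, which would erode the configuration at C5; β-hydride elimination of the alkylnickel intermediate before ring closure; and cyclotrimerisation of the alkyne. The fallback uses known chemistry and secures C5 by separation instead of induction. It sets out from 8 and 11. The established ligand-achiral nickel-catalysed intermolecular alkyne insertion into 3-substituted cyclobutanones (Ni(cod)2, PCy3, toluene, 100 °C) should give 14 together with its C5 epimer, the (5R)-configured 3-silyl-2-(silyloxymethyl)cyclohexenone F1. The pair is taken through the conditions of step 9 to 15 and its C5 epimer, the (5S)-configured hydroxymethyl enone F2. These are diastereomers and are to be separated by preparative HPLC on a chiral stationary phase. The route is rejoined at 15.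

2. Step 5. Two processes are at risk: C–C bond formation at the terminal instead of the internal alkyne carbon (linear instead of branched diene), and homocoupling of the alkyne. The fallback builds the same diene by allylmetalation and cross-metathesis; it sets out from 3 and 4 and rejoins the route at 7. Markovnikov allylindation of 3 (allyl bromide, indium powder, THF, rt to 60 °C) should give 1,1-dimethoxy-3-(penta-1,4-dien-2-yl)cyclobutane F3. One-carbon homologation of epoxide 4 with excess dimethylsulfonium methylide (Me3S+ I−, n-BuLi, THF, −10 °C to rt), which breaks no bond to the stereocentre, should give (R)-2-methylbut-3-ene-1,2-diol F4. Acetonide formation as in step 4 gives (R)-2,2,4-trimethyl-4-vinyl-1,3-dioxolane F5. Olefin cross-metathesis of F3 with F5 (second-generation Grubbs catalyst, RuCl2(=CHPh)(H2IMes)(PCy3), CH2Cl2, 40 °C) should then join the monosubstituted alkene of F3 to the non-dimerising vinyl group of F5 with E geometry and deliver 7.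

3. Step 9. Two processes are at risk: incomplete cleavage of the C3–Si bond, and base-induced degradation of the liberated hydroxymethyl enone (γ-deprotonation with double-bond migration, oxa-Michael oligomerisation). The fallback takes silicon off at the allylic-alcohol oxidation level and restores the ketone last; it sets out from 14 and rejoins the route at 17. Luche reduction (NaBH4, CeCl3·7H2O, MeOH, 0 °C) should give the (5S)-3-silyl-2-(silyloxymethyl)cyclohex-2-en-1-ol F6 as a mixture of C1 epimers. Bu4NF·3H2O in THF should then effect the well-known alkoxide-assisted protodesilylation of this non-conjugated Z-γ-hydroxy alkenylsilane together with O-desilylation and give the (5R)-2-(hydroxymethyl)cyclohex-2-en-1-ol F7. AcOH/H2O opens the dioxolane to the tetraol F8. i-PrCOCl (2.2 equiv) with 2,4,6-collidine in CH2Cl2 at −78 °C acylates the two primary hydroxyls to the bis(2-methylpropanoate) F9. MnO2 in CH2Cl2 oxidises the secondary allylic alcohol, which erases the C1 mixture and gives 17.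

**Further compounds**

F1 | step 8 | (5R)-3-[benzyl(dimethyl)silyl]-2-{[(tert-butyldimethylsilyl)oxy]methyl}-5-{(4E)-5-[(4R)-2,2,4-trimethyl-1,3-dioxolan-4-yl]penta-1,4-dien-2-yl}cyclohex-2-en-1-one (C5 epimer of 14) | C=C(C/C=C/[C@@]1(C)OC(C)(C)OC1)[C@H]1CC([Si](C)(C)Cc2ccccc2)=C(CO[Si](C)(C)C(C)(C)C)C(=O)C1
F2 | step 8 | (5S)-2-(hydroxymethyl)-5-{(4E)-5-[(4R)-2,2,4-trimethyl-1,3-dioxolan-4-yl]penta-1,4-dien-2-yl}cyclohex-2-en-1-one (C5 epimer of 15) | C=C(C/C=C/[C@@]1(C)OC(C)(C)OC1)[C@H]1CC=C(CO)C(=O)C1
F3 | step 5 | 1,1-dimethoxy-3-(penta-1,4-dien-2-yl)cyclobutane | C=CCC(=C)C1CC(OC)(OC)C1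
F4 | step 5 | (R)-2-methylbut-3-ene-1,2-diol | C=C[C@@](C)(O)CO
F5 | step 5 | (R)-2,2,4-trimethyl-4-vinyl-1,3-dioxolane | C=C[C@@]1(C)OC(C)(C)OC1
F6 | step 9 | (5S)-3-[benzyl(dimethyl)silyl]-2-{[(tert-butyldimethylsilyl)oxy]methyl}-5-{(4E)-5-[(4R)-2,2,4-trimethyl-1,3-dioxolan-4-yl]penta-1,4-dien-2-yl}cyclohex-2-en-1-ol (mixture of C1 epimers) | C=C(C/C=C/[C@@]1(C)OC(C)(C)OC1)[C@@H]1CC([Si](C)(C)Cc2ccccc2)=C(CO[Si](C)(C)C(C)(C)C)C(O)C1
F7 | step 9 | (5R)-2-(hydroxymethyl)-5-{(4E)-5-[(4R)-2,2,4-trimethyl-1,3-dioxolan-4-yl]penta-1,4-dien-2-yl}cyclohex-2-en-1-ol (mixture of C1 epimers) | C=C(C/C=C/[C@@]1(C)OC(C)(C)OC1)[C@@H]1CC=C(CO)C(O)C1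
F8 | step 9 | (5R)-5-[(4E,6R)-6,7-dihydroxy-6-methylhepta-1,4-dien-2-yl]-2-(hydroxymethyl)cyclohex-2-en-1-ol (mixture of C1 epimers) | C=C(C/C=C/[C@@](C)(O)CO)[C@@H]1CC=C(CO)C(O)C1
F9 | step 9 | [(2R,3E)-2-hydroxy-6-{(1R)-5-hydroxy-4-[(isobutyryloxy)methyl]cyclohex-3-en-1-yl}-2-methylhepta-3,6-dien-1-yl] 2-methylpropanoate (mixture of carbinol epimers in the ring) | C=C(C/C=C/[C@@](C)(O)COC(=O)C(C)C)[C@@H]1CC=C(COC(=O)C(C)C)C(O)C1
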